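**Plan**

- Core numbering (hexahydro-1H-indene): C1 (Me), C2 (C=O), C3 (Et), C3a, C4 (Et, CO2H), C5 (Et, styryl), C6=C7 (Et on C7), C7a. The cyclohexene C3a–C4–C5–C6=C7–C7a has its double bond opposite the carboxyl-bearing C3a–C4 edge, and the five-membered ring spans C3a–C7a. Cutting C4–C5 and C3a–C7a together (retro-[4+2]) therefore opens both rings to one linear all-E tetraenoate with C1–C2–C3 as the tether.
- In the open chain C2 is a silyl ether and the acid a tert-butyl ester, so the allylic centres C1 and C3 cannot enolise; ketone and acid are restored after ring formation.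
- Further chain cuts: C3a=C4 (Wittig), C6–C7 (hydrozirconation/Negishi coupling of an ethyl alkyne with a bromodiene), C1–C2 (anti-selective allenylzinc addition), C3–C3a (auxiliary-controlled hydroxymethylation), styrene C=C (Horner–Wadsworth–Emmons).
- Forward: C3 aldehyde, then the C1–C2–C3 stereotriad carrying the alkyne, then triene, then enoate; the cyclohexene and the cyclopentane then arise together in one thermal step, followed by deprotection and oxidation at C2.
- Stereochemistry: C3 from the Evans auxiliary; C1 (and the temporary C2 carbinol) from (2S)-but-3-yn-2-ol by chirality transfer; C3a, C4, C5 and C7a from the cycloaddition (alkene geometries, ester-endo mode, A1,3 strain at C1 and C3).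

Key step: step 15

Assumption: imide 1 (the N-butanoyl derivative of the Evans benzyl oxazolidinone) is taken as a purchasable compound.

**Route**

Step 1
Reactants: 1 (4S)-4-benzyl-3-butanoyl-1,3-oxazolidin-2-one; 2 1,3,5-trioxane
Product: 4 (4S)-4-benzyl-3-[(2R)-2-(hydroxymethyl)butanoyl]-1,3-oxazolidin-2-one, via titanium (Z)-enolate 3 (not isolated)
Conditions: TiCl4, i-Pr2NEt, CH2Cl2, 0 °C; then 2, TiCl4, 0 °C
Reagents that add atoms: none
Why: Auxiliary-controlled hydroxymethylation (Evans titanium-enolate alkylation type): the chelated (Z)-enolate 3 is attacked by formaldehyde, released from 2 by TiCl4, on the face opposite the benzyl group, which sets the future C3 centre as 2R in 4.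

Step 2
Reactants: 4 (4S)-4-benzyl-3-[(2R)-2-(hydroxymethyl)butanoyl]-1,3-oxazolidin-2-one
Product: 5 (2R)-2-(hydroxymethyl)-N-methoxy-N-methylbutanamide
Conditions: MeNH(OMe)·HCl, AlMe3, CH2Cl2, −15 → 0 °C
Reagents that add atoms: N,O-dimethylhydroxylamine hydrochloride, CNOC.Cl
Why: Weinreb transamination with the aluminium amide made in the flask, assisted by the free β-hydroxyl, should cleave the exocyclic acyl group without touching the α-centre and return the auxiliary.

Step 3
Reactants: 5 (2R)-2-(hydroxymethyl)-N-methoxy-N-methylbutanamide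
Product: 6 (2R)-N-methoxy-N-methyl-2-{[(triethylsilyl)oxy]methyl}butanamide
Conditions: Et3SiCl, imidazole, CH2Cl2, 0 °C
Reagents that add atoms: chlorotriethylsilane, CC[Si](CC)(CC)Cl
Why: Standard O-silylation of the primary alcohol; the triethylsilyl ether is chosen because a primary one can later be oxidised directly to the aldehyde.

Step 4
Reactants: 6 (2R)-N-methoxy-N-methyl-2-{[(triethylsilyl)oxy]methyl}butanamide
Product: 7 (2R)-2-{[(triethylsilyl)oxy]methyl}butanal
Conditions: i-Bu2AlH, THF, −78 °C; aq. potassium sodium tartrate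
Reagents that add atoms: none
Why: Hydride reduction of the N-methoxy-N-methylamide stops at the aldehyde level, and passing through the amide avoids a free hydroxyl next to the silyl ether, so the centre cannot racemise by 1,5-silyl migration between the two CH2O arms; 7 is used crude to limit α-epimerisation.

Step 5
Reactants: 8 (2S)-but-3-yn-2-ol; 9 iodoethane
Product: 11 (2S)-hex-3-yn-2-ol, via dilithium alkynide alkoxide 10 (not isolated)
Conditions: n-BuLi (2.1 equiv), THF, −78 → 0 °C; then DMPU, 9, 0 °C → rt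
Reagents that add atoms: none
Why: Acetylide alkylation of the dianion at carbon, the lithium alkoxide being the poorer nucleophile; the carbinol centre is not involved.

Step 6
Reactants: 11 (2S)-hex-3-yn-2-ol
Product: 12 (2S)-hex-3-yn-2-yl methanesulfonate
Conditions: MsCl, Et3N, CH2Cl2, −78 → 0 °C
Reagents that add atoms: methanesulfonyl chloride, CS(=O)(=O)Cl
Why: Sulfonylation at oxygen with retention of configuration; 12 is used without chromatography.

Step 7
Reactants: 7 (2R)-2-{[(triethylsilyl)oxy]methyl}butanal; 12 (2S)-hex-3-yn-2-yl methanesulfonate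
Product: 14 (3R,4R,5R)-5-methyl-3-{[(triethylsilyl)oxy]methyl}non-6-yn-4-ol, via allenylzinc 13 (not isolated)
Conditions: Pd(OAc)2 (5 mol %), PPh3 (5 mol %), Et2Zn (3 equiv), THF, −78 → −20 °C
Reagents that add atoms: none
Why: Marshall propargylation: zerovalent palladium displaces the mesylate in anti SN2' fashion, Et2Zn transmetalates to the axially chiral allenylzinc 13, and this adds to 7 through a closed six-membered SE2' transition state, so the methyl-bearing centre comes from 12 by chirality transfer (net inversion) and the carbinol centre from the anti preference of that transition state, under reagent control because the two α-substituents of 7 differ little in size.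

Step 8
Reactants: 14 (3R,4R,5R)-5-methyl-3-{[(triethylsilyl)oxy]methyl}non-6-yn-4-ol
Product: 15 (3R,4R,5R)-5-methyl-4-[(triethylsilyl)oxy]-3-{[(triethylsilyl)oxy]methyl}non-6-yne
Conditions: Et3SiOTf, 2,6-lutidine, CH2Cl2, −78 → 0 °C
Reagents that add atoms: triethylsilyl trifluoromethanesulfonate, CC[Si](CC)(CC)OS(=O)(=O)C(F)(F)F
Why: Silyl triflate silylation of the hindered secondary alcohol; the bulky ether also shields the nearer alkyne carbon in step 11.

Step 9
Reactants: 16 2-ethylprop-2-enal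
Product: 18 (2E)-2-(bromomethylidene)butanal, via dibromo aldehyde 17 (not isolated)
Conditions: Br2, CH2Cl2, −78 → 0 °C; then Et3N, 0 °C → rt
Reagents that add atoms: bromine, BrBr
Why: Bromine addition followed by amine-induced dehydrobromination (the tertiary α-bromide leaves with the acidified BrCH2 proton) should give the conjugated β-bromoenal as the more stable E isomer, as in the known preparation of (E)-3-bromo-2-methylprop-2-enal.

Step 10
Reactants: 18 (2E)-2-(bromomethylidene)butanal; 19 diethyl benzylphosphonate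
Product: 21 [(1E,3E)-4-bromo-3-ethylbuta-1,3-dien-1-yl]benzene, via sodium phosphonate carbanion 20 (not isolated)
Conditions: NaN(SiMe3)2, THF, −78 °C; then 18, −78 °C → rt
Reagents that add atoms: none
Why: Horner–Wadsworth–Emmons olefination with a benzylic phosphonate gives the E styrene, and the C–Br bond and its geometry stay intact because carbonyl addition outruns attack at the β-carbon.

Step 11
Reactants: 15 (3R,4R,5R)-5-methyl-4-[(triethylsilyl)oxy]-3-{[(triethylsilyl)oxy]methyl}non-6-yne; 21 [(1E,3E)-4-bromo-3-ethylbuta-1,3-dien-1-yl]benzene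
Product: 24 [(1E,3E,5E,7R,8R,9R)-3,5-diethyl-7-methyl-8-[(triethylsilyl)oxy]-9-{[(triethylsilyl)oxy]methyl}undeca-1,3,5-trien-1-yl]benzene, via alkenylzirconocene chloride 22 (not isolated), via alkenylzinc chloride 23 (not isolated)
Conditions: Cp2Zr(H)Cl (2 equiv), THF, 50 °C; then ZnCl2, 21, Pd(PPh3)4 (5 mol %), THF, rt → 40 °C
Reagents that add atoms: none
Why: Hydrozirconation/Negishi coupling: syn addition of Zr–H, equilibrated with excess hydride so that zirconium rests on the less hindered, ethyl-bearing alkyne carbon (22), then transmetalation to zinc (23) and palladium-catalysed alkenyl–alkenyl coupling with retention at both partners, which fixes the E geometry of both trisubstituted alkenes.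

Step 12
Reactants: 24 [(1E,3E,5E,7R,8R,9R)-3,5-diethyl-7-methyl-8-[(triethylsilyl)oxy]-9-{[(triethylsilyl)oxy]methyl}undeca-1,3,5-trien-1-yl]benzene
Product: 26 (2S,3R,4R,5E,7E,9E)-2,6,8-triethyl-4-methyl-10-phenyl-3-[(triethylsilyl)oxy]deca-5,7,9-trienal, via alkoxysulfonium chloride 25 (not isolated)
Conditions: (COCl)2, DMSO, CH2Cl2, −78 → −40 °C; then Et3N, −78 → 0 °C
Reagents that add atoms: none
Why: Swern oxidation carried out directly on the silyl ether: chlorodimethylsulfonium chloride exchanges only the unhindered primary triethylsilyl group (the flanked secondary one is inert), and Et3N then collapses 25 to the aldehyde at low temperature without α-epimerisation.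

Step 13
Reactants: 27 tert-butyl 2-bromobutanoate
Product: 29 tert-butyl 2-(triphenyl-λ5-phosphanylidene)butanoate, via phosphonium bromide 28 (not isolated)
Conditions: PPh3, toluene, 90 °C; then aq. NaOH, CH2Cl2, 0 °C
Reagents that add atoms: triphenylphosphine, c1ccc(cc1)P(c1ccccc1)c1ccccc1
Why: SN2 quaternisation of the α-bromo ester and deprotonation of the salt give the ester-stabilised ylide.

Step 14
Reactants: 26 (2S,3R,4R,5E,7E,9E)-2,6,8-triethyl-4-methyl-10-phenyl-3-[(triethylsilyl)oxy]deca-5,7,9-trienal; 29 tert-butyl 2-(triphenyl-λ5-phosphanylidene)butanoate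
Product: 30 tert-butyl (2E,4R,5R,6R,7E,9E,11E)-2,4,8,10-tetraethyl-6-methyl-12-phenyl-5-[(triethylsilyl)oxy]dodeca-2,7,9,11-tetraenoate
Conditions: toluene, 70 °C
Reagents that add atoms: none
Why: Wittig olefination with a stabilised α-branched ylide should give the (E)-2-ethyl enoate under neutral conditions, so the α-stereocentre of 26 is kept; 30 is purified quickly and taken on at once.

Step 15
Reactants: 30 tert-butyl (2E,4R,5R,6R,7E,9E,11E)-2,4,8,10-tetraethyl-6-methyl-12-phenyl-5-[(triethylsilyl)oxy]dodeca-2,7,9,11-tetraenoate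
Product: 31 tert-butyl (1R,2R,3R,3aS,4S,5R,7aS)-3,4,5,7-tetraethyl-1-methyl-5-[(E)-2-phenylethenyl]-2-[(triethylsilyl)oxy]-2,3,3a,4,5,7a-hexahydro-1H-indene-4-carboxylate
Conditions: toluene (0.02 M), BHT (cat.), argon, dark, 110 °C
Reagents that add atoms: none
Why: Thermal, concerted, suprafacial [4+2] cycloaddition (type 1 intramolecular Diels–Alder reaction) of the C7=C8–C9=C10 diene of 30, whose HOMO is raised by two ethyl groups and the styryl group, with the C2=C3 enoate, forming C3–C7 and C2–C10 in one event; the closest known reaction type is the intramolecular Diels–Alder reaction of (E,E,E)-nona-2,7,9-trienoates to trans-fused hexahydroindenes. The cyclohexene closes as the cycloadduct ring and the cyclopentane, in the fused mode, as the ring of the three-atom tether C4–C5–C6, its closing bond C3–C7 becoming C3a–C7a of 31. The two quaternary centres C4 and C5 of 31 follow stereospecifically from the E geometry of the enoate and of the C9=C10 alkene (ester cis to styryl, the two ethyl groups cis), and the trans ring fusion follows from the transition state with the ester endo and the tether anti. The absolute sense is relayed from C6 (methyl) and C4 (ethyl) of 30: each allylic C–H lies in the plane of its alkene to avoid A1,3 strain with the cis ethyl group on C8 or C2, so methyl and ethyl sit pseudo-equatorial on the forming five-membered ring. Because these two centres are 1,3-anti, only the trans-fused transition state on one π-face accommodates both, so endo/exo and facial selectivity are secured by the same element, while the silyloxy group at C5 is a spectator. Periselectivity for the C7–C10 diene follows from the tether length, since the styryl-containing diene could only close a strained medium ring.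

Step 16
Reactants: 31 tert-butyl (1R,2R,3R,3aS,4S,5R,7aS)-3,4,5,7-tetraethyl-1-methyl-5-[(E)-2-phenylethenyl]-2-[(triethylsilyl)oxy]-2,3,3a,4,5,7a-hexahydro-1H-indene-4-carboxylate
Product: 32 (1R,2R,3R,3aS,4S,5R,7aS)-3,4,5,7-tetraethyl-2-hydroxy-1-methyl-5-[(E)-2-phenylethenyl]-2,3,3a,4,5,7a-hexahydro-1H-indene-4-carboxylic acid
Conditions: CF3CO2H/CH2Cl2 (1:4), H2O (2 equiv), anisole, 0 °C → rt
Reagents that add atoms: none
Why: Acidolysis: the tert-butyl ester cleaves by alkyl–oxygen fission, which is indifferent to the crowding of a carboxyl on a quaternary carbon, and the triethylsilyl ether is hydrolysed in the same operation.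

Step 17
Reactants: 32 (1R,2R,3R,3aS,4S,5R,7aS)-3,4,5,7-tetraethyl-2-hydroxy-1-methyl-5-[(E)-2-phenylethenyl]-2,3,3a,4,5,7a-hexahydro-1H-indene-4-carboxylic acid
Product: 33 (1R,3R,3aS,4S,5R,7aS)-3,4,5,7-tetraethyl-1-methyl-2-oxo-5-[(E)-2-phenylethenyl]-2,3,3a,4,5,7a-hexahydro-1H-indene-4-carboxylic acid
Conditions: Dess–Martin periodinane, CH2Cl2, 0 °C → rt
Reagents that add atoms: none
Why: Dess–Martin oxidation of the secondary alcohol tolerates the free acid and both alkenes, and the α-centres C1 and C3 already hold the all-trans arrangement that is also the thermodynamic one, so enolisation of the new ketone cannot erode them.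

**Compound list**

1 | (4S)-4-benzyl-3-butanoyl-1,3-oxazolidin-2-one | CCCC(=O)N1[C@@H](Cc2ccccc2)COC1=O | starting material
2 | 1,3,5-trioxane | C1OCOCO1 | starting material
3 | trichlorotitanium (Z)-enolate of 1 | CC/C=C(\O[Ti](Cl)(Cl)Cl)N1[C@@H](Cc2ccccc2)COC1=O | intermediate
4 | (4S)-4-benzyl-3-[(2R)-2-(hydroxymethyl)butanoyl]-1,3-oxazolidin-2-one | CC[C@H](CO)C(=O)N1[C@@H](Cc2ccccc2)COC1=O | intermediate
5 | (2R)-2-(hydroxymethyl)-N-methoxy-N-methylbutanamide | CC[C@H](CO)C(=O)N(C)OC | intermediate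
6 | (2R)-N-methoxy-N-methyl-2-{[(triethylsilyl)oxy]methyl}butanamide | CC[C@H](CO[Si](CC)(CC)CC)C(=O)N(C)OC | intermediate
7 | (2R)-2-{[(triethylsilyl)oxy]methyl}butanal | CC[C@H](CO[Si](CC)(CC)CC)C=O | intermediate
8 | (2S)-but-3-yn-2-ol | C[C@H](O)C#C | starting material
9 | iodoethane | CCI | starting material
10 | dilithium salt (alkoxide and C4 alkynide) of (2S)-but-3-yn-2-ol | C[C@H]([O-])C#[C-].[Li+].[Li+] | intermediate
11 | (2S)-hex-3-yn-2-ol | C[C@H](O)C#CCC | intermediate
12 | (2S)-hex-3-yn-2-yl methanesulfonate | C[C@H](OS(C)(=O)=O)C#CCC | intermediate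
13 | ethyl[(M)-hexa-3,4-dien-3-yl]zinc | CCC([Zn]CC)=[C@]=C(C)[H] | intermediate
14 | (3R,4R,5R)-5-methyl-3-{[(triethylsilyl)oxy]methyl}non-6-yn-4-ol (4,5-anti, 3,4-syn) | CCC#C[C@@H](C)[C@@H](O)[C@H](CC)CO[Si](CC)(CC)CC | intermediate
15 | (3R,4R,5R)-5-methyl-4-[(triethylsilyl)oxy]-3-{[(triethylsilyl)oxy]methyl}non-6-yne | CCC#C[C@@H](C)[C@@H](O[Si](CC)(CC)CC)[C@H](CC)CO[Si](CC)(CC)CC | intermediate
16 | 2-ethylprop-2-enal | CCC(=C)C=O | starting material
17 | 2-bromo-2-(bromomethyl)butanal (racemic) | CCC(Br)(CBr)C=O | intermediate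
18 | (2E)-2-(bromomethylidene)butanal | Br/C=C(\CC)C=O | intermediate
19 | diethyl benzylphosphonate | CCOP(=O)(Cc1ccccc1)OCC | starting material
20 | sodium (diethoxyphosphoryl)(phenyl)methanide | CCOP(=O)([CH-]c1ccccc1)OCC.[Na+] | intermediate
21 | [(1E,3E)-4-bromo-3-ethylbuta-1,3-dien-1-yl]benzene | Br/C=C(\CC)/C=C/c1ccccc1 | intermediate
22 | chlorobis(cyclopentadienyl){(3E,5R,6R,7R)-5-methyl-6-[(triethylsilyl)oxy]-7-{[(triethylsilyl)oxy]methyl}non-3-en-3-yl}zirconium | CC/C(=C\[C@@H](C)[C@@H](O[Si](CC)(CC)CC)[C@H](CC)CO[Si](CC)(CC)CC)[Zr](Cl)(C1C=CC=C1)C1C=CC=C1 | intermediate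
23 | chloro{(3E,5R,6R,7R)-5-methyl-6-[(triethylsilyl)oxy]-7-{[(triethylsilyl)oxy]methyl}non-3-en-3-yl}zinc | CC/C(=C\[C@@H](C)[C@@H](O[Si](CC)(CC)CC)[C@H](CC)CO[Si](CC)(CC)CC)[Zn]Cl | intermediate
24 | [(1E,3E,5E,7R,8R,9R)-3,5-diethyl-7-methyl-8-[(triethylsilyl)oxy]-9-{[(triethylsilyl)oxy]methyl}undeca-1,3,5-trien-1-yl]benzene | c1ccccc1/C=C/C(CC)=C/C(CC)=C/[C@@H](C)[C@@H](O[Si](CC)(CC)CC)[C@H](CC)CO[Si](CC)(CC)CC | intermediate
25 | {[(2R,3R,4R,5E,7E,9E)-2,6,8-triethyl-4-methyl-10-phenyl-3-[(triethylsilyl)oxy]deca-5,7,9-trien-1-yl]oxy}dimethylsulfonium chloride | c1ccccc1/C=C/C(CC)=C/C(CC)=C/[C@@H](C)[C@@H](O[Si](CC)(CC)CC)[C@H](CC)CO[S+](C)C.[Cl-] | intermediate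
26 | (2S,3R,4R,5E,7E,9E)-2,6,8-triethyl-4-methyl-10-phenyl-3-[(triethylsilyl)oxy]deca-5,7,9-trienal | c1ccccc1/C=C/C(CC)=C/C(CC)=C/[C@@H](C)[C@@H](O[Si](CC)(CC)CC)[C@H](CC)C=O | intermediate
27 | tert-butyl 2-bromobutanoate (racemic) | CCC(Br)C(=O)OC(C)(C)C | starting material
28 | (1-tert-butoxy-1-oxobutan-2-yl)triphenylphosphonium bromide | CCC(C(=O)OC(C)(C)C)[P+](c1ccccc1)(c1ccccc1)c1ccccc1.[Br-] | intermediate
29 | tert-butyl 2-(triphenyl-λ5-phosphanylidene)butanoate | CCC(C(=O)OC(C)(C)C)=P(c1ccccc1)(c1ccccc1)c1ccccc1 | intermediate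
30 | tert-butyl (2E,4R,5R,6R,7E,9E,11E)-2,4,8,10-tetraethyl-6-methyl-12-phenyl-5-[(triethylsilyl)oxy]dodeca-2,7,9,11-tetraenoate | c1ccccc1/C=C/C(CC)=C/C(CC)=C/[C@@H](C)[C@@H](O[Si](CC)(CC)CC)[C@H](CC)/C=C(\CC)C(=O)OC(C)(C)C | intermediate
31 | tert-butyl (1R,2R,3R,3aS,4S,5R,7aS)-3,4,5,7-tetraethyl-1-methyl-5-[(E)-2-phenylethenyl]-2-[(triethylsilyl)oxy]-2,3,3a,4,5,7a-hexahydro-1H-indene-4-carboxylate | CCC1=C[C@](/C=C/c2ccccc2)(CC)[C@@](CC)(C(=O)OC(C)(C)C)[C@H]2[C@H]1[C@@H](C)[C@@H](O[Si](CC)(CC)CC)[C@@H]2CC | intermediate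
32 | (1R,2R,3R,3aS,4S,5R,7aS)-3,4,5,7-tetraethyl-2-hydroxy-1-methyl-5-[(E)-2-phenylethenyl]-2,3,3a,4,5,7a-hexahydro-1H-indene-4-carboxylic acid | CCC1=C[C@](/C=C/c2ccccc2)(CC)[C@@](CC)(C(=O)O)[C@H]2[C@H]1[C@@H](C)[C@@H](O)[C@@H]2CC | intermediate
33 | (1R,3R,3aS,4S,5R,7aS)-3,4,5,7-tetraethyl-1-methyl-2-oxo-5-[(E)-2-phenylethenyl]-2,3,3a,4,5,7a-hexahydro-1H-indene-4-carboxylic acid | CCC1=C[C@](/C=C/c2ccccc2)(CC)[C@@](CC)(C(=O)O)[C@H]2[C@H]1[C@@H](C)C(=O)[C@@H]2CC | target

**Step count and risks**

Total step count: 17. Longest linear sequence: 12 steps (steps 1–4, 7, 8, 11, 12, 14–17, from imide 1).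

Steps most likely to fail:

1. Step 15. Two adjacent quaternary carbons are formed, so the cycloaddition may be slow enough for thermal [1,5]-hydrogen shift in the diene or loss of endo/exo discrimination to compete. The fallback uses a stronger dienophile that a Lewis acid can activate. Setting out from aldehyde 26, Wittig reaction with 2-(triphenyl-λ5-phosphanylidene)butanal (toluene, 90 °C) would give the tetraenal F6. Me2AlCl (CH2Cl2, −78 → −20 °C) should then bring about the same endo cycloaddition at low temperature and give the trans-fused carbaldehyde F7. Oxidation with NaClO2/NaH2PO4/2-methylbut-2-ene (t-BuOH/H2O) would give the silyloxy acid F8, and HF·pyridine (THF) would free the alcohol, returning to the route at hydroxy acid 32.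

2. Step 11. Regiocontrol of the Zr–H addition (ethyl against branched alkyl) may be incomplete, or transmetalation and coupling of the α-branched alkenylmetal may be slow, giving regioisomeric trienes or protodemetalation. The fallback builds the alkene by carbonyl olefination in place of alkyne hydrometalation. Setting out from aldehyde 7, (E)-crotylboration with the enantiomer of (E)-but-2-enylbis(isopinocampheyl)borane that delivers the 3,4-anti (3R,4R) adduct would give the homoallylic alcohol F1. Et3SiOTf/2,6-lutidine would give the bis-silyl ether F2, and ozonolysis (O3, CH2Cl2, −78 °C; PPh3) the α-methyl aldehyde F3. Wittig reaction with 2-(triphenyl-λ5-phosphanylidene)butanal (toluene, 90 °C) would give the (E)-enal F4, and a second Wittig reaction with the same ylide (toluene, 110 °C) the (E,E)-dienal F5. Horner–Wadsworth–Emmons reaction with 19 (NaN(SiMe3)2, THF) then returns to the route at triene 24.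

3. Step 16. Acid may protonate the C6=C7 alkene with capture of the cation by the neighbouring carboxyl, or the tert-butyl cation may alkylate the styrene. The fallback uses a fluoride-labile ester so that no acid is needed. Setting out from aldehyde 26, Wittig reaction with 2-(trimethylsilyl)ethyl 2-(triphenyl-λ5-phosphanylidene)butanoate (toluene, 70 °C) would give the tetraenoate F9, and the cycloaddition under the conditions of step 15 the adduct F10. Bu4NF (THF, rt) would then remove the silyl ether and, by fluoride-induced fragmentation, the ester in one operation, returning to the route at hydroxy acid 32.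

**Further compounds**

F1 | step 11 | (3R,4R,5R)-3-methyl-5-{[(triethylsilyl)oxy]methyl}hept-1-en-4-ol | C=C[C@@H](C)[C@@H](O)[C@H](CC)CO[Si](CC)(CC)CC
F2 | step 11 | (3R,4R,5R)-3-methyl-4-[(triethylsilyl)oxy]-5-{[(triethylsilyl)oxy]methyl}hept-1-ene | C=C[C@@H](C)[C@@H](O[Si](CC)(CC)CC)[C@H](CC)CO[Si](CC)(CC)CC
F3 | step 11 | (2S,3S,4R)-2-methyl-3-[(triethylsilyl)oxy]-4-{[(triethylsilyl)oxy]methyl}hexanal | O=C[C@@H](C)[C@@H](O[Si](CC)(CC)CC)[C@H](CC)CO[Si](CC)(CC)CC
F4 | step 11 | (2E,4R,5R,6R)-2-ethyl-4-methyl-5-[(triethylsilyl)oxy]-6-{[(triethylsilyl)oxy]methyl}oct-2-enal | O=C/C(CC)=C/[C@@H](C)[C@@H](O[Si](CC)(CC)CC)[C@H](CC)CO[Si](CC)(CC)CC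
F5 | step 11 | (2E,4E,6R,7R,8R)-2,4-diethyl-6-methyl-7-[(triethylsilyl)oxy]-8-{[(triethylsilyl)oxy]methyl}deca-2,4-dienal | O=C/C(CC)=C/C(CC)=C/[C@@H](C)[C@@H](O[Si](CC)(CC)CC)[C@H](CC)CO[Si](CC)(CC)CC
F6 | step 15 | (2E,4R,5R,6R,7E,9E,11E)-2,4,8,10-tetraethyl-6-methyl-12-phenyl-5-[(triethylsilyl)oxy]dodeca-2,7,9,11-tetraenal | c1ccccc1/C=C/C(CC)=C/C(CC)=C/[C@@H](C)[C@@H](O[Si](CC)(CC)CC)[C@H](CC)/C=C(\CC)C=O
F7 | step 15 | (1R,2R,3R,3aS,4S,5R,7aS)-3,4,5,7-tetraethyl-1-methyl-5-[(E)-2-phenylethenyl]-2-[(triethylsilyl)oxy]-2,3,3a,4,5,7a-hexahydro-1H-indene-4-carbaldehyde | CCC1=C[C@](/C=C/c2ccccc2)(CC)[C@@](CC)(C=O)[C@H]2[C@H]1[C@@H](C)[C@@H](O[Si](CC)(CC)CC)[C@@H]2CC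
F8 | step 15 | (1R,2R,3R,3aS,4S,5R,7aS)-3,4,5,7-tetraethyl-1-methyl-5-[(E)-2-phenylethenyl]-2-[(triethylsilyl)oxy]-2,3,3a,4,5,7a-hexahydro-1H-indene-4-carboxylic acid | CCC1=C[C@](/C=C/c2ccccc2)(CC)[C@@](CC)(C(=O)O)[C@H]2[C@H]1[C@@H](C)[C@@H](O[Si](CC)(CC)CC)[C@@H]2CC
F9 | step 16 | 2-(trimethylsilyl)ethyl (2E,4R,5R,6R,7E,9E,11E)-2,4,8,10-tetraethyl-6-methyl-12-phenyl-5-[(triethylsilyl)oxy]dodeca-2,7,9,11-tetraenoate | c1ccccc1/C=C/C(CC)=C/C(CC)=C/[C@@H](C)[C@@H](O[Si](CC)(CC)CC)[C@H](CC)/C=C(\CC)C(=O)OCC[Si](C)(C)C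
F10 | step 16 | 2-(trimethylsilyl)ethyl (1R,2R,3R,3aS,4S,5R,7aS)-3,4,5,7-tetraethyl-1-methyl-5-[(E)-2-phenylethenyl]-2-[(triethylsilyl)oxy]-2,3,3a,4,5,7a-hexahydro-1H-indene-4-carboxylate | CCC1=C[C@](/C=C/c2ccccc2)(CC)[C@@](CC)(C(=O)OCC[Si](C)(C)C)[C@H]2[C@H]1[C@@H](C)[C@@H](O[Si](CC)(CC)CC)[C@@H]2CC
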